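**Retrosynthetic overview**

1. No ring is formed. The resorcinol ring is bought intact as 5-bromoresorcinol 1, and the acyclic target is cut into an arylalkene half and a C8 allylic acetate half.
2. Aryl–C1 bond: B-alkyl Suzuki coupling of 1 with the mono-9-BBN adduct 3 of nona-1,8-diene 2 gives alkenylresorcinol 4, without protecting groups.
3. C10–O bond (key step, sets the only stereocentre): enantioselective, branch-selective allylic C–H acetoxylation of oct-1-ene 5 gives (R)-oct-1-en-3-yl acetate 6.
4. C8=C9 (Z): Z-selective cross-metathesis of 4 with 6 gives target 7.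

Assumption: the side chain is numbered C1–C15 from the ring, the SMILES is read as 8Z,10R, and 1, 2 and 5 are taken as commercial.

**Route**

Step 1
Reactants: 1 5-bromobenzene-1,3-diol; 2 nona-1,8-diene
Product: 4 5-(non-8-en-1-yl)benzene-1,3-diol, via non-8-enyl-9-BBN 3 (not isolated)
Conditions: 9-BBN (1.3 equiv), 2 (5 equiv), THF, 0 °C→rt, excess 2 removed in vacuo; then 1 (1.0 equiv), PdCl2(dppf) (5 mol %), 3 M aq K3PO4 (5 equiv), THF/DMF, 60 °C; 1 M HCl work-up
Reagents that add atoms: none
Why: 9-BBN hydroborates one terminal alkene of the excess symmetrical diene anti-Markovnikov, and the B-alkyl borane then undergoes B-alkyl Suzuki–Miyaura coupling with the aryl bromide, whose C–Br carbon is meta to both (deprotonated) hydroxyls and so still adds to Pd(0); no stereocentre is formed.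

Step 2
Reactants: 5 oct-1-ene
Product: 6 (R)-oct-1-en-3-yl acetate
Conditions: Pd(OAc)2 (10 mol %), chiral aryl sulfoxide–oxazoline L* (12 mol %; (S)-4-tert-butyl-2-[2-((R)-p-tolylsulfinyl)phenyl]-4,5-dihydrooxazole or its antipode), 2,6-dimethyl-1,4-benzoquinone (1.5 equiv), AcOH (3 equiv), toluene, 45 °C
Reagents that add atoms: acetic acid, CC(=O)O
Why: Proposed new method: enantioselective, branch-selective intermolecular allylic C–H acetoxylation of an unactivated α-olefin, in which sulfoxide-assisted, acetate-mediated C–H cleavage gives an (S,N)Pd(allyl) acetate that reacts as the σ-allyl with Pd on the CH2 terminus and a cis κ1-acetate, the acetate carbonyl oxygen is delivered to C3 in a quinone-promoted seven-membered inner-sphere C–O reductive elimination (hence branched), the oxazoline tert-butyl group blocks one face of the C2=C3 unit in that transition state so that C3 forms as R (the ligand antipode is fixed in a first screen by chiral GC), and the quinone reoxidises Pd(0); the closest known reaction type is Pd(II)/sulfoxide-catalysed allylic C–H oxidation, namely the racemic branch-selective acetoxylation of α-olefins with a bis-sulfoxide ligand and the enantioselective intramolecular allylic C–H etherification with sulfoxide–oxazoline ligands.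

Step 3
Reactants: 4 5-(non-8-en-1-yl)benzene-1,3-diol; 6 (R)-oct-1-en-3-yl acetate
Product: 7 (8Z,10R)-1-(3,5-dihydroxyphenyl)pentadec-8-en-10-yl acetate
Conditions: 6 (3 equiv), cyclometalated Z-selective Ru catalyst (C,C-chelating N-adamantyl/N-2,6-diisopropylphenyl NHC, nitrato, o-isopropoxybenzylidene; 5 mol %), THF (0.5 M), 35 °C, static vacuum, 4 added over 2 h
Reagents that add atoms: none
Why: Z-selective olefin cross-metathesis, in which the chelated Ru–NHC catalyst forms side-bound ruthenacyclobutanes with both substituents pointing away from the N-aryl group so that C8=C9 forms cis, the hindered α-branched acetate 6 does not homodimerise and is used in excess, ethene loss drives the reaction, and the C10 stereocentre, the acetate and the free phenols are not touched.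

**Compound list**

1 | 5-bromobenzene-1,3-diol (5-bromoresorcinol) | Oc1cc(O)cc(Br)c1 | starting material
2 | nona-1,8-diene | C=CCCCCCC=C | starting material
3 | 9-(non-8-en-1-yl)-9-borabicyclo[3.3.1]nonane (non-8-enyl-9-BBN; not isolated) | C=CCCCCCCCB1C2CCCC1CCC2 | intermediate
4 | 5-(non-8-en-1-yl)benzene-1,3-diol | C=CCCCCCCCc1cc(O)cc(O)c1 | intermediate
5 | oct-1-ene | C=CCCCCCC | starting material
6 | (R)-oct-1-en-3-yl acetate | CCCCC[C@H](C=C)OC(C)=O | intermediate
7 | (8Z,10R)-1-(3,5-dihydroxyphenyl)pentadec-8-en-10-yl acetate (CNP0315732.1) | CCCCC[C@H](/C=C\CCCCCCCc1cc(O)cc(O)c1)OC(C)=O | target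

**Step count and risks**

Total step count: 3. Longest linear sequence: 2 steps (1 → 4 → 7, or 5 → 6 → 7).

The three steps most likely to fail, in order of risk:

Step 2 (the proposed new step). The risks are that acetate attacks outer-sphere and gives linear (E)-oct-2-enyl acetate, and that the enantioselectivity is low. The fallback uses known chemistry, sets out from 5 and comes back at 6. Racemic branch-selective allylic C–H acetoxylation of 5 (Pd(OAc)2/1,2-bis(phenylsulfinyl)ethane 10 mol %, 1,4-benzoquinone 2 equiv, AcOH 4 equiv, CH2Cl2, 40 °C) gives rac-oct-1-en-3-yl acetate F1. Immobilised Candida antarctica lipase B with n-butanol in MTBE at 30 °C is then run to about 55–60 % conversion. The lipase cleaves the (S)-acetate (vinyl in its medium pocket, pentyl in its large pocket) to (S)-oct-1-en-3-ol and leaves the (R)-acetate, which is 6 (at most about 45 % from F1). The same lipase treatment can also polish material of insufficient ee from step 2.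

Step 3. The risks are low turnover with the α-branched allylic acetate, homodimerisation of 4, and catalyst loss through the free phenols. The fallback replaces metathesis by an sp2–sp3 Suzuki coupling at C7–C8; it sets out from 6 and 1 and comes back at 7. Ozonolysis of 6 (O3, CH2Cl2, −78 °C; then PPh3) gives, through the ozonide (1R)-1-(1,2,4-trioxolan-3-yl)hexyl acetate F2, the aldehyde (R)-1-oxoheptan-2-yl acetate F3. A Stork–Zhao olefination (Ph3P=CHI from (iodomethyl)triphenylphosphonium iodide and NaHMDS, THF/DMPU, −78 °C) turns this into the Z-vinyl iodide (R,Z)-1-iodooct-1-en-3-yl acetate F4. Separately, hepta-1,6-diene (5 equiv) is mono-hydroborated with 9-BBN to 9-(hept-6-en-1-yl)-9-borabicyclo[3.3.1]nonane F5 and coupled with 1 as in step 1 to 5-(hept-6-en-1-yl)benzene-1,3-diol F6. F6 is hydroborated with 9-BBN (3.3 equiv, THF, rt; the phenols take up borane as aryloxyboranes that the aqueous base hydrolyses again) to 9-[7-(3,5-dihydroxyphenyl)heptyl]-9-borabicyclo[3.3.1]nonane F7. B-alkyl Suzuki coupling of F7 with F4 (PdCl2(dppf), AsPh3, Cs2CO3, DMF/THF/H2O, rt) proceeds with retention of the Z geometry and gives 7.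

Step 1. The risks are the statistical mono-hydroboration of the diene and interference of the free phenoxides with the borane or the catalyst. The fallback reverses the polarity (aryl nucleophile, alkyl electrophile) and avoids the diene; it sets out from 1 and comes back at 4. Silylation of 1 (TBSCl, imidazole, DMF, rt) gives 1-bromo-3,5-bis(tert-butyldimethylsilyloxy)benzene F8. Mg turnings (THF, 50 °C) convert this into [3,5-bis(tert-butyldimethylsilyloxy)phenyl]magnesium bromide F9. Alkylation with commercial 9-bromonon-1-ene under Li2CuCl4 catalysis (3 mol %, THF/NMP, 0 °C→rt) gives [5-(non-8-en-1-yl)-1,3-phenylene]bis(oxy)bis(tert-butyldimethylsilane) F10. TBAF (THF, 0 °C) frees the phenols and gives 4.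

**Further compounds**

F1 | step 2 | rac-oct-1-en-3-yl acetate | CCCCCC(C=C)OC(C)=O
F2 | step 3 | (1R)-1-(1,2,4-trioxolan-3-yl)hexyl acetate | CCCCC[C@H](C1OCOO1)OC(C)=O
F3 | step 3 | (R)-1-oxoheptan-2-yl acetate | CCCCC[C@H](C=O)OC(C)=O
F4 | step 3 | (R,Z)-1-iodooct-1-en-3-yl acetate | CCCCC[C@H](/C=C\I)OC(C)=O
F5 | step 3 | 9-(hept-6-en-1-yl)-9-borabicyclo[3.3.1]nonane | C=CCCCCCB1C2CCCC1CCC2
F6 | step 3 | 5-(hept-6-en-1-yl)benzene-1,3-diol | C=CCCCCCc1cc(O)cc(O)c1
F7 | step 3 | 9-[7-(3,5-dihydroxyphenyl)heptyl]-9-borabicyclo[3.3.1]nonane | Oc1cc(O)cc(CCCCCCCB2C3CCCC2CCC3)c1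
F8 | step 1 | 1-bromo-3,5-bis(tert-butyldimethylsilyloxy)benzene | CC(C)(C)[Si](C)(C)Oc1cc(Br)cc(O[Si](C)(C)C(C)(C)C)c1
F9 | step 1 | [3,5-bis(tert-butyldimethylsilyloxy)phenyl]magnesium bromide | CC(C)(C)[Si](C)(C)Oc1cc([Mg]Br)cc(O[Si](C)(C)C(C)(C)C)c1
F10 | step 1 | [5-(non-8-en-1-yl)-1,3-phenylene]bis(oxy)bis(tert-butyldimethylsilane) | C=CCCCCCCCc1cc(O[Si](C)(C)C(C)(C)C)cc(O[Si](C)(C)C(C)(C)C)c1
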